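You must decide whether to charge the reagent as written or cut it, and the noon run shows how.

| flask | solid substrate | reagent | remark | time |
|---|---|---|---|---|
| noon | 0.40 M | 2 equiv | run made earlier |  |
| flask | 0.80 M | 2.00 equiv |  | 20 min |

noon run (percent of the solid substrate charged)

| time / min | mono adduct / % | solid substrate / % |
|---|---|---|
| 0.833 | 10.9 | 0.1 |
| 2.50 | 30.5 | 0 |
| 5.00 | 50.0 | 0.2 |
| 6.00 | 56.2 | 1.0 |
| 10.0 | 71.9 | 0 |
| 12.0 | 75.2 | 0 |
| 15.0 | 81.5 | 0.5 |

(scatter of a reading: 0.5 percentage points)

- solid, in amounts per volume of the solution: solid substrate
- at the start none of the solid substrate is in solution

- equivalents of reagent to solid substrate, everything else as given, that leave most mono adduct at 20 min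
- the amount of mono adduct then, in percent of the solid substrate charged
- the amount of mono adduct with the amounts as given

At 0.833 min the noon run reads 0.1 % solid substrate yet 10.9 % mono adduct, so where is the other 89.0 %? I take it as dissolved and unreacted, and call it starting material. In that run the dissolved, unreacted share is larger than the mono adduct, so I write the rate as k[starting material][reagent]. Each addition removes one of each, so [reagent] − [starting material] stays frozen, here at 0.40 M, and ln([reagent]/[starting material]) climbs steadily. By 5.00 min that ratio has gone from 2 to 3.00, which gives k = 0.203 /M/min: the addition constant, the climb per minute per molar of difference.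

Assuming the flask's solid dissolves quickly too, its difference is 0.80 M, so by 20 min I reckon 1.99 % starting material left. The noon mono adduct at 15.0 min reads 1.1 percentage points below this reckoning, against a scatter of 0.5 points. I read that as over-addition; scaled for doubled concentrations and the longer time, it becomes 3 points. My estimate is 95.0 % mono adduct, with the best charge a little above 2.00 equiv.

The forecast gave 75.5 % as charged and 90 % at 0.99 equiv, holding that “the solid feeds the solution slowly and what dissolves reacts at once”.

    starting material + reagent → mono adduct (k = 0.210 /M/min)
    reagent + mono adduct ⇌ bis adduct (K = 0.330 /M, k = 0.00330 /M/min)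
    solid substrate ⇌ starting material, rate k3*(cs3 - [starting material]) while solid is left; crystals form when [starting material] > cs3 (solubility = 0.500 M, k = 5.60 /min)

The flask gives 93.8 % as charged and 94.0 % at 2.16 equiv, with 2.12 % starting material left at 20.0 min. Now take the neighbouring flask with 0.500 equiv of reagent, the limiting reagent there. While solid lasts, I hold [starting material] at the solubility of 0.50 M, and with the same constant [reagent] falls by 0.102 /min from 0.400 M. I reckon the solid gone after 13.7 min; from then on the difference is frozen at 0.400 M and the ratio of starting material to reagent climbs from 5.00. So 20 min leaves 13.6 % of the reagent and makes 43.2 % mono adduct. That neighbouring flask gives 13 % of its reagent left and 43.1 % mono adduct.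

(The readings are simulated with constants of no real substance, and the scatter is random.)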